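**Retrosynthetic overview**

1. The 1,2-dioxepine ring is made last. The dienolate of a 12E enal acetal takes up O2 at C11, and the C11 hydroperoxide closes on the unmasked C15 aldehyde. The 7α-hydroxyl is set just before by allylic oxidation at C7.
2. The enal acetal is joined at C11–C12 from albicanyl iodide (as its organolithium) and an enaminal that delivers the 12E enal with C15 already an acetal.
3. Albicanyl iodide comes from a C11/C17 γ-lactone, whose C17 oxygen is exchanged for the exocyclic C8=C17 methylene. The lactone comes from the cycloadduct with loss of the auxiliary.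
4. The cycloadduct comes from an acyclic triene imide by an intramolecular Diels–Alder reaction that forms C5–C10 and C8–C9 together, so rings A and B arise in one step. The enabling feature is that C9 of ring B carries C11, which can be an acyl group: C9=C10 (with the C10 methyl) is then a dienophile, C5=C6–C7=C8 the diene, and C1–C4 with the gem-dimethyl carbon C4 the tether.
5. The triene imide is assembled from 2,2-dimethylpent-4-enal (C1–C5), triethyl 4-phosphonocrotonate (C6–C8, C17), the E enol triflate of methyl acetoacetate (C9–C11, C20) and an oxazolidinone auxiliary.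

Key step: step 8

Remark: labdane numbering is used for all compounds (decalin C1–C10, C18/C19 on C4, C20 on C10, C17 on C8, side chain C11–C16); C15 is a peroxyhemiacetal carbon that can epimerise by ring opening, and the 15S epimer drawn is assumed to be the thermodynamically preferred one.

**Route**

Step 1
Reactants: 1 2,2-dimethylpent-4-enal; 2 triethyl 4-phosphonocrotonate
Product: 3 ethyl (2E,4E)-6,6-dimethylnona-2,4,8-trienoate
Conditions: 2, LiN(SiMe3)2, THF, −78 °C; then 1, −78 °C → rt
Reagents that add atoms: none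
Why: Vinylogous Horner–Wadsworth–Emmons olefination: the lithiated phosphonate adds through its α-carbon to the non-enolisable neopentyl aldehyde and should give the 2E,4E dienoate that maps onto C5=C6–C7=C8–C17.

Step 2
Reactants: 3 ethyl (2E,4E)-6,6-dimethylnona-2,4,8-trienoate
Product: 4 (2E,4E)-6,6-dimethylnona-2,4,8-trien-1-ol
Conditions: i-Bu2AlH (2.5 equiv), CH2Cl2, −78 °C; aq. potassium sodium tartrate work-up
Reagents that add atoms: none
Why: 1,2-Reduction of the conjugated ester by i-Bu2AlH at low temperature should give the dienol without touching the diene or the terminal alkene.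

Step 3
Reactants: 4 (2E,4E)-6,6-dimethylnona-2,4,8-trien-1-ol
Product: 5 benzyl (2E,4E)-6,6-dimethylnona-2,4,8-trien-1-yl ether
Conditions: NaH, BnBr, Bu4NI (cat.), THF, 0 °C → rt
Reagents that add atoms: benzyl bromide, BrCc1ccccc1
Why: Williamson etherification; the benzyl group masks the C17 oxygen through the Lewis-acid step and is later removed by the same hydrogenation that saturates C6=C7.

Step 4
Reactants: 6 methyl acetoacetate
Product: 7 methyl (2E)-3-(trifluoromethylsulfonyloxy)but-2-enoate
Conditions: (CF3SO2)2O, aq. Me4NOH, hexanes, 5 °C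
Reagents that add atoms: trifluoromethanesulfonic anhydride, O=S(=O)(OS(=O)(=O)C(F)(F)F)C(F)(F)F
Why: O-Sulfonylation of the non-chelated tetramethylammonium enolate of the β-keto ester (stereodivergent enol triflate formation) should place the triflate trans to the ester (2E), the geometry that the coupling transfers to C9=C10.

Step 5
Reactants: 5 benzyl (2E,4E)-6,6-dimethylnona-2,4,8-trien-1-yl ether; 7 methyl (2E)-3-(trifluoromethylsulfonyloxy)but-2-enoate
Product: 9 methyl (2E,8E,10E)-12-(benzyloxy)-3,7,7-trimethyldodeca-2,8,10-trienoate, via alkylborane 8 (not isolated)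
Conditions: 9-BBN (1.2 equiv), THF, 0 °C → rt; then 7, Pd(dppf)Cl2 (5 mol %), K3PO4, DMF/H2O, 50 °C
Reagents that add atoms: none
Why: 9-BBN hydroborates only the monosubstituted alkene (boron at C1), and the B-alkyl Suzuki–Miyaura coupling with the enol triflate proceeds with retention, so the tether ends trans and the C20 methyl cis to the ester.

Step 6
Reactants: 9 methyl (2E,8E,10E)-12-(benzyloxy)-3,7,7-trimethyldodeca-2,8,10-trienoate
Product: 10 (2E,8E,10E)-12-(benzyloxy)-3,7,7-trimethyldodeca-2,8,10-trienoic acid
Conditions: LiOH, THF/MeOH/H2O, 45 °C; then aq. HCl to pH 3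
Reagents that add atoms: lithium hydroxide, [Li+].[OH-]
Why: Saponification of the methyl ester; the ether and the three alkenes are inert to aqueous hydroxide.

Step 7
Reactants: 10 (2E,8E,10E)-12-(benzyloxy)-3,7,7-trimethyldodeca-2,8,10-trienoic acid; 11 (4S)-4-benzyl-1,3-oxazolidin-2-one
Product: 13 (4S)-4-benzyl-3-[(2E,8E,10E)-12-(benzyloxy)-3,7,7-trimethyldodeca-2,8,10-trienoyl]-1,3-oxazolidin-2-one, via mixed pivalic anhydride 12 (not isolated)
Conditions: t-BuCOCl, Et3N, THF, −20 °C; then LiCl, 11, rt
Reagents that add atoms: none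
Why: N-Acylation of the oxazolidinone through the mixed pivalic anhydride (LiCl/Et3N variant), which does not isomerise the enoate.

Step 8
Reactants: 13 (4S)-4-benzyl-3-[(2E,8E,10E)-12-(benzyloxy)-3,7,7-trimethyldodeca-2,8,10-trienoyl]-1,3-oxazolidin-2-one
Product: 14 (4S)-4-benzyl-3-{[(1S,2S,4aS,8aS)-2-[(benzyloxy)methyl]-5,5,8a-trimethyl-1,2,4a,5,6,7,8,8a-octahydronaphthalen-1-yl]carbonyl}-1,3-oxazolidin-2-one (trans-fused; labdane locants 5α-H, 8β-CH2OBn, 9β-acyl, 10β-CH3, C6=C7)
Conditions: Me2AlCl (2.0 equiv), CH2Cl2, −30 → 0 °C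
Reagents that add atoms: none
Why: Me2AlCl gives a cationic aluminium chelate of the two imide carbonyls, which locks the enoyl unit s-cis and lowers its LUMO, so that the tethered 8E,10E diene adds across C9=C10 in a concerted, asynchronous [4+2] cycloaddition; the closest known reaction type is the Lewis-acid-promoted intramolecular Diels–Alder reaction of trienoyl imides that carry a chiral oxazolidinone auxiliary. C5–C10 and C8–C9 form together: ring B closes as the cyclohexene of the suprafacial [4+2] array, and ring A closes as the six-membered ring made of the C1–C4 tether and the new C5–C10 bond. C9 and the quaternary C10 take their relative configuration from the E dienophile (methyl cis to the acyl group, tether trans), and C5 from the endo transition state with the acyl group under the diene and the tether exo, which gives the trans ring fusion. C8 follows from the E geometry of the distal diene bond, so its benzyloxymethyl group ends cis to C11; this is used in step 9 and erased in step 11. The absolute sense is set by the (4S)-benzyl group, which shields one face of the chelated enoyl plane so that the diene should add to the si face of C9 (the enantiomeric auxiliary would give the antipode). The step needs endo over exo selectivity and one dienophile face; the bidentate chelate, the E,E diene and the gem-dimethyl carbon C4 in the tether (Thorpe–Ingold compression) are what secure them.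

Step 9
Reactants: 14 cycloadduct imide (5α-H, 8β-CH2OBn, 9β-acyl, 10β-CH3, C6=C7)
Product: 16 cis-fused γ-lactone (11,17-olide; 8α-H; 9α-H), via hydroxy imide 15 (not isolated)
Conditions: H2 (1 atm), Pd/C (10 wt % Pd), EtOAc, rt; filter; then DBU (0.2 equiv), CH2Cl2, rt
Reagents that add atoms: none
Why: Hydrogenation over palladium saturates C6=C7 and hydrogenolyses the benzyl ether; the freed C17 hydroxyl is cis to the C11 imide (a consequence of the endo cycloaddition) and, with catalytic DBU, should acylate intramolecularly (5-exo-trig lactonisation) with release of the auxiliary 11, which is recovered.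

Step 10
Reactants: 16 cis-fused γ-lactone (11,17-olide)
Product: 17 17-(phenylselanyl) acid (5α-H, 8α-H, 8β-CH2SePh, 9β-CO2H, 10β-CH3)
Conditions: PhSeH, NaH, THF, 0 °C; then 16, DMF, 110 °C; aq. HCl work-up
Reagents that add atoms: benzeneselenol, [SeH]c1ccccc1
Why: SN2 opening of the γ-lactone at its primary O–CH2 carbon (alkyl–oxygen cleavage) by the soft, weakly basic selenolate, a known lactone-to-selanyl-acid conversion that should not epimerise C9.

Step 11
Reactants: 17 17-(phenylselanyl) acid
Product: 19 albicanic acid (8(17)-ene; 5α-H, 9β-CO2H, 10β-CH3), via selenoxide 18 (not isolated)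
Conditions: H2O2 (30 % aq.), pyridine, THF, 0 → 40 °C
Reagents that add atoms: none
Why: Oxidation to the selenoxide and thermal syn-elimination (selenoxide elimination); the only β-hydrogen is H8, so the exocyclic C8=C17 alkene is the single possible product and the temporary stereocentre C8 disappears.

Step 12
Reactants: 19 albicanic acid
Product: 20 (5S,9S,10S)-albicanol (11-hydroxy, 8(17)-ene)
Conditions: LiAlH4, Et2O, 0 °C → rt
Reagents that add atoms: none
Why: LiAlH4 reduction of the carboxylic acid to the primary alcohol; the isolated 1,1-disubstituted alkene is not reduced.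

Step 13
Reactants: 20 (5S,9S,10S)-albicanol
Product: 21 albicanyl iodide (11-iodo, 8(17)-ene)
Conditions: I2, PPh3, imidazole, toluene, 60 °C
Reagents that add atoms: iodine, II
Why: Appel-type iodination of the primary alcohol by SN2 at C11.

Step 14
Reactants: 22 methyl 4,4-dimethoxybutanoate
Product: 23 4,4-dimethoxybutanal
Conditions: i-Bu2AlH (1.05 equiv), CH2Cl2, −78 °C
Reagents that add atoms: none
Why: Partial reduction of the ester to the aldehyde through the tetrahedral aluminium hemiacetal that is stable at −78 °C.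

Step 15
Reactants: 23 4,4-dimethoxybutanal
Product: 24 (2E)-2-[(dimethylamino)methylidene]-4,4-dimethoxybutanal
Conditions: Me2NCH(OMe)2 (3 equiv), neat, 80 °C
Reagents that add atoms: N,N-dimethylformamide dimethyl acetal, COC(OC)N(C)C
Why: Condensation of the α-methylene group of the aldehyde with the amide acetal (aminomethylenation) gives the push–pull enaminal, a 2-substituted 3-aminoacrolein.

Step 16
Reactants: 21 albicanyl iodide; 24 (2E)-2-[(dimethylamino)methylidene]-4,4-dimethoxybutanal
Product: 27 (12E)-15,15-dimethoxylabda-8(17),12-dien-16-al, via albicanyllithium 25 (not isolated), via lithium alkoxide adduct 26 (not isolated)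
Conditions: 21, t-BuLi (2.1 equiv), Et2O/pentane, −78 °C; then 24, THF, −78 → 0 °C; then aq. AcOH/NaOAc (pH 4–5), rt
Reagents that add atoms: water, O
Why: Iodine–lithium exchange and 1,2-addition of the primary alkyllithium to the aldehyde of the vinylogous formamide, followed by mild acid hydrolysis in which the carbinol oxygen leaves as water and the vinylogous iminium ion takes up water with loss of dimethylamine (formylvinyl cation equivalent; addition–elimination at the aminomethylidene carbon would converge on the same enal), should give the thermodynamically favoured 12E enal with the acetal intact.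

Step 17
Reactants: 27 (12E)-15,15-dimethoxylabda-8(17),12-dien-16-al
Product: 28 (12E)-7α-hydroxy-15,15-dimethoxylabda-8(17),12-dien-16-al
Conditions: SeO2 (0.5 equiv), t-BuOOH (anhydrous, 3 equiv), CH2Cl2, 0 °C → rt
Reagents that add atoms: selenium dioxide (oxygen carrier), O=[Se]=O; tert-butyl hydroperoxide (terminal oxidant), CC(C)(C)OO
Why: Riley allylic oxidation: ene reaction of SeO2 at the electron-rich exocyclic alkene with loss of the axial H7α and [2,3]-sigmatropic return of oxygen to C7 on the α face should give the axial 7α-alcohol (7R), the usual outcome for 8(17)-ene drimanes and labdanes; the enal alkene is too electron-poor to react.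

Step 18
Reactants: 28 (12E)-7α-hydroxy-15,15-dimethoxylabda-8(17),12-dien-16-al
Product: 32 target (5S,7R,9R,10S,11S,15S)-7,15-dihydroxy-11,15-epidioxylabda-8(17),12-dien-16-al, via dipotassium dienolate 29 (not isolated), via hydroperoxy acetal 30 (not isolated), via hydroperoxy dialdehyde 31 (not isolated)
Conditions: KN(SiMe3)2 (2.2 equiv), THF, −78 °C; dry O2, −78 °C; AcOH (3 equiv), −78 °C; then THF/aq. HCl (0.5 M), 0 °C → rt
Reagents that add atoms: dioxygen, O=O; water, O
Why: Proposed new method: γ-deprotonation at C11 (the only carbonyl-stabilised site once C15 is an acetal) gives the s-trans dienolate, which should transfer one electron to triplet O2 and recombine at the γ-terminus C11 to keep the enal conjugated and the 12E geometry, with oxygen arriving anti to the quaternary C10 in the conformer where H9 eclipses the dienolate plane (11S); acid then unmasks the C15 aldehyde and the C11 hydroperoxide adds to it to close the seven-membered ring, which only C15 can reach because C11 and C14 are cis on C12=C13, while C15 settles by ring–chain equilibration; the closest known reaction types are the base-mediated γ-autoxidation of enone dienolates and steroidal dienol ethers to γ-hydroperoxy enones and the addition of hydroperoxides to aldehydes to give peroxyhemiacetals.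

**Compound list**

1 | 2,2-dimethylpent-4-enal | C=CCC(C)(C)C=O | starting material
2 | triethyl 4-phosphonocrotonate | CCOC(=O)/C=C/CP(=O)(OCC)OCC | starting material
3 | ethyl (2E,4E)-6,6-dimethylnona-2,4,8-trienoate | CCOC(=O)/C=C/C=C/C(C)(C)CC=C | intermediate
4 | (2E,4E)-6,6-dimethylnona-2,4,8-trien-1-ol | OC/C=C/C=C/C(C)(C)CC=C | intermediate
5 | benzyl (2E,4E)-6,6-dimethylnona-2,4,8-trien-1-yl ether | C=CCC(C)(C)/C=C/C=C/COCc1ccccc1 | intermediate
6 | methyl acetoacetate | COC(=O)CC(C)=O | starting material
7 | methyl (2E)-3-(trifluoromethylsulfonyloxy)but-2-enoate | COC(=O)/C=C(\C)OS(=O)(=O)C(F)(F)F | intermediate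
8 | 9-[(5E,7E)-9-(benzyloxy)-4,4-dimethylnona-5,7-dien-1-yl]-9-borabicyclo[3.3.1]nonane (not isolated) | C(CCC(C)(C)/C=C/C=C/COCc1ccccc1)B1C2CCCC1CCC2 | intermediate
9 | methyl (2E,8E,10E)-12-(benzyloxy)-3,7,7-trimethyldodeca-2,8,10-trienoate | COC(=O)/C=C(\C)CCCC(C)(C)/C=C/C=C/COCc1ccccc1 | intermediate
10 | (2E,8E,10E)-12-(benzyloxy)-3,7,7-trimethyldodeca-2,8,10-trienoic acid | OC(=O)/C=C(\C)CCCC(C)(C)/C=C/C=C/COCc1ccccc1 | intermediate
11 | (4S)-4-benzyl-1,3-oxazolidin-2-one | O=C1N[C@@H](Cc2ccccc2)CO1 | starting material
12 | mixed pivalic anhydride of acid 10 (not isolated) | CC(C)(C)C(=O)OC(=O)/C=C(\C)CCCC(C)(C)/C=C/C=C/COCc1ccccc1 | intermediate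
13 | (4S)-4-benzyl-3-[(2E,8E,10E)-12-(benzyloxy)-3,7,7-trimethyldodeca-2,8,10-trienoyl]-1,3-oxazolidin-2-one | O=C(/C=C(\C)CCCC(C)(C)/C=C/C=C/COCc1ccccc1)N1[C@@H](Cc2ccccc2)COC1=O | intermediate
14 | (4S)-4-benzyl-3-{[(1S,2S,4aS,8aS)-2-[(benzyloxy)methyl]-5,5,8a-trimethyl-1,2,4a,5,6,7,8,8a-octahydronaphthalen-1-yl]carbonyl}-1,3-oxazolidin-2-one | c1ccccc1COC[C@H]1C=C[C@H]2C(C)(C)CCC[C@]2(C)[C@H]1C(=O)N1[C@@H](Cc2ccccc2)COC1=O | intermediate
15 | hydroxy imide: 17-hydroxy, C6–C7 saturated analogue of 14 (5α-H, 8β-CH2OH, 9β-acyl, 10β-CH3; not isolated) | OC[C@H]1CC[C@H]2C(C)(C)CCC[C@]2(C)[C@H]1C(=O)N1[C@@H](Cc2ccccc2)COC1=O | intermediate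
16 | cis-fused γ-lactone, 11,17-olide (5α-H, 8α-H, 9α-H, 10β-CH3) | O=C1OC[C@H]2CC[C@H]3C(C)(C)CCC[C@]3(C)[C@@H]12 | intermediate
17 | 17-(phenylselanyl) acid (5α-H, 8β-CH2SePh, 9β-CO2H, 10β-CH3) | c1ccccc1[Se]C[C@H]1CC[C@H]2C(C)(C)CCC[C@]2(C)[C@H]1C(=O)O | intermediate
18 | selenoxide of 17 (not isolated) | c1ccccc1[Se](=O)C[C@H]1CC[C@H]2C(C)(C)CCC[C@]2(C)[C@H]1C(=O)O | intermediate
19 | albicanic acid (8(17)-ene, 9β-CO2H) | C=C1CC[C@H]2C(C)(C)CCC[C@]2(C)[C@H]1C(=O)O | intermediate
20 | (5S,9S,10S)-albicanol | C=C1CC[C@H]2C(C)(C)CCC[C@]2(C)[C@H]1CO | intermediate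
21 | albicanyl iodide (11-iodo, 8(17)-ene) | C=C1CC[C@H]2C(C)(C)CCC[C@]2(C)[C@H]1CI | intermediate
22 | methyl 4,4-dimethoxybutanoate | COC(=O)CCC(OC)OC | starting material
23 | 4,4-dimethoxybutanal | O=CCCC(OC)OC | intermediate
24 | (2E)-2-[(dimethylamino)methylidene]-4,4-dimethoxybutanal | CN(C)/C=C(/C=O)CC(OC)OC | intermediate
25 | albicanyllithium (not isolated) | C=C1CC[C@H]2C(C)(C)CCC[C@]2(C)[C@H]1C[Li] | intermediate
26 | lithium alkoxide adduct of 25 and 24 (carbinol epimers; not isolated) | C=C1CC[C@H]2C(C)(C)CCC[C@]2(C)[C@H]1CC([O-])C(CC(OC)OC)=CN(C)C.[Li+] | intermediate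
27 | (12E)-15,15-dimethoxylabda-8(17),12-dien-16-al | C=C1CC[C@H]2C(C)(C)CCC[C@]2(C)[C@H]1C/C=C(/C=O)CC(OC)OC | intermediate
28 | (12E)-7α-hydroxy-15,15-dimethoxylabda-8(17),12-dien-16-al | C=C1[C@H](O)C[C@H]2C(C)(C)CCC[C@]2(C)[C@H]1C/C=C(/C=O)CC(OC)OC | intermediate
29 | dipotassium 7-alkoxide 11,13(16)-dienolate of 28 (not isolated) | C=C1[C@H]([O-])C[C@H]2C(C)(C)CCC[C@]2(C)[C@H]1/C=C/C(CC(OC)OC)=C/[O-].[K+].[K+] | intermediate
30 | (11S,12E)-11-hydroperoxy-7α-hydroxy-15,15-dimethoxylabda-8(17),12-dien-16-al (not isolated) | C=C1[C@H](O)C[C@H]2C(C)(C)CCC[C@]2(C)[C@H]1[C@@H](OO)/C=C(/C=O)CC(OC)OC | intermediate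
31 | (11S,12E)-11-hydroperoxy-7α-hydroxylabda-8(17),12-diene-15,16-dial (not isolated) | C=C1[C@H](O)C[C@H]2C(C)(C)CCC[C@]2(C)[C@H]1[C@@H](OO)/C=C(/C=O)CC=O | intermediate
32 | (5S,7R,9R,10S,11S,15S)-7,15-dihydroxy-11,15-epidioxylabda-8(17),12-dien-16-al (CNP0269954.1) | C=C1[C@H](O)C[C@H]2C(C)(C)CCC[C@]2(C)[C@H]1[C@@H]1C=C(C=O)C[C@@H](O)OO1 | target

**Step count and risks**

Total step count: 18. Longest linear sequence: 15 steps (steps 1–3, 5–13 and 16–18).

The three steps most likely to fail, the riskiest first:

Risk 1 is step 18, the step that rests on a new method. Oxygen may be taken up at C13 instead of C11, the facial selectivity at C11 may be low, or the hydroperoxide anion may collapse by Kornblum–DeLaMare elimination to the 11-ketone before the quench. The fallback for step 18 is a singlet-oxygen ene route built on known reaction types and sets out from 28. The same γ-deprotonation (KN(SiMe3)2, THF, −78 °C) gives 29, and an immediate kinetic quench under argon (AcOH, −78 °C) should give, by α-protonation, the deconjugated aldehyde (11E)-7α-hydroxy-15,15-dimethoxylabda-8(17),11-dien-16-al F1. A Schenck ene photooxygenation (O2, tetraphenylporphyrin, visible light, CH2Cl2, −30 °C) should then add oxygen at C11 with transfer of the doubly activated H13 and return the double bond into conjugation. This comes back to the route at 30, which is carried through the acid treatment of step 18 to 32.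

Risk 2 is step 8. The β,β-disubstituted enoyl imide may react too slowly at the temperatures at which the aluminium chelate keeps endo and facial control, so that exo (cis-fused) cyclisation, ionisation of the dienyl benzyl ether or poor facial selectivity intervene. The fallback for step 8 replaces auxiliary control by catalyst control and sets out from acid 10. Acylation of 1,3-oxazolidin-2-one through the mixed anhydride 12 (t-BuCOCl, Et3N, THF, −20 °C; then LiCl and the oxazolidinone, rt) should give the achiral imide 3-[(2E,8E,10E)-12-(benzyloxy)-3,7,7-trimethyldodeca-2,8,10-trienoyl]-1,3-oxazolidin-2-one F2. The dicationic divalent copper complex [Cu(t-Bu-box)](SbF6)2 (10 mol %, CH2Cl2, rt; t-Bu-box is 2,2'-(propane-2,2-diyl)bis(4-tert-butyl-4,5-dihydro-1,3-oxazole), used as the enantiomer whose square-planar chelate leaves the si face of C9 open) binds the imide as a chelate and is a stronger activator. It should give the trans-fused cycloadduct 3-{[(1S,2S,4aS,8aS)-2-[(benzyloxy)methyl]-5,5,8a-trimethyl-1,2,4a,5,6,7,8,8a-octahydronaphthalen-1-yl]carbonyl}-1,3-oxazolidin-2-one F3. Hydrogenation (H2, Pd/C, EtOAc, rt) gives the 17-hydroxy imide F4, which DBU should lactonise with release of 1,3-oxazolidin-2-one, and the fallback comes back to the route at 16.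

Risk 3 is step 17. The allylic alcohol may be over-oxidised to the 7-ketone, the selenium reagent may attack the enal, or the dimethyl acetal may be lost under the acidic conditions. The fallback for step 17 oxidises before the side chain is attached and sets out from iodide 21. The same Riley oxidation (SeO2, t-BuOOH, CH2Cl2) on this robust substrate should give 7α-hydroxyalbicanyl iodide F5, and silylation (t-BuMe2SiOSO2CF3, 2,6-lutidine, CH2Cl2) gives 7α-(tert-butyldimethylsilyloxy)albicanyl iodide F6. Iodine–lithium exchange (t-BuLi, Et2O/pentane, −78 °C) gives 7α-(tert-butyldimethylsilyloxy)albicanyllithium F7, which adds to enaminal 24 to give the lithium alkoxide adduct F8. Hydrolysis with aq. AcOH/NaOAc should then give (12E)-7α-(tert-butyldimethylsilyloxy)-15,15-dimethoxylabda-8(17),12-dien-16-al F9. Desilylation with Bu4NF buffered by AcOH in THF comes back to the route at 28.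

Further compounds
F1 | step 18 | (11E)-7α-hydroxy-15,15-dimethoxylabda-8(17),11-dien-16-al (C13 epimers) | C=C1[C@H](O)C[C@H]2C(C)(C)CCC[C@]2(C)[C@H]1/C=C/C(C=O)CC(OC)OC
F2 | step 8 | 3-[(2E,8E,10E)-12-(benzyloxy)-3,7,7-trimethyldodeca-2,8,10-trienoyl]-1,3-oxazolidin-2-one | O=C(/C=C(\C)CCCC(C)(C)/C=C/C=C/COCc1ccccc1)N1CCOC1=O
F3 | step 8 | 3-{[(1S,2S,4aS,8aS)-2-[(benzyloxy)methyl]-5,5,8a-trimethyl-1,2,4a,5,6,7,8,8a-octahydronaphthalen-1-yl]carbonyl}-1,3-oxazolidin-2-one | c1ccccc1COC[C@H]1C=C[C@H]2C(C)(C)CCC[C@]2(C)[C@H]1C(=O)N1CCOC1=O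
F4 | step 8 | 17-hydroxy imide: C6–C7 saturated, debenzylated analogue of F3 (5α-H, 8β-CH2OH, 9β-acyl, 10β-CH3) | OC[C@H]1CC[C@H]2C(C)(C)CCC[C@]2(C)[C@H]1C(=O)N1CCOC1=O
F5 | step 17 | 7α-hydroxyalbicanyl iodide | C=C1[C@H](O)C[C@H]2C(C)(C)CCC[C@]2(C)[C@H]1CI
F6 | step 17 | 7α-(tert-butyldimethylsilyloxy)albicanyl iodide | C=C1[C@H](O[Si](C)(C)C(C)(C)C)C[C@H]2C(C)(C)CCC[C@]2(C)[C@H]1CI
F7 | step 17 | 7α-(tert-butyldimethylsilyloxy)albicanyllithium | C=C1[C@H](O[Si](C)(C)C(C)(C)C)C[C@H]2C(C)(C)CCC[C@]2(C)[C@H]1C[Li]
F8 | step 17 | lithium alkoxide adduct of F7 and 24 (carbinol epimers) | C=C1[C@H](O[Si](C)(C)C(C)(C)C)C[C@H]2C(C)(C)CCC[C@]2(C)[C@H]1CC([O-])C(CC(OC)OC)=CN(C)C.[Li+]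
F9 | step 17 | (12E)-7α-(tert-butyldimethylsilyloxy)-15,15-dimethoxylabda-8(17),12-dien-16-al | C=C1[C@H](O[Si](C)(C)C(C)(C)C)C[C@H]2C(C)(C)CCC[C@]2(C)[C@H]1C/C=C(/C=O)CC(OC)OC
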